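**Assumption (one line):** labdane numbering (C1–C20, normal series: 5α-H, 9α-H, 10β-CH3) is used for the terpenoid part and flavone numbering (primed for ring B) for the quinone part; (2E,6E)-farnesyl acetate, propyne and diosmetin are bought.

## Retrosynthetic overview

1. Last step: intermolecular endo Diels–Alder of the unprotected (12Z)-triene diol 17 with the flavone ring-B para-quinone 19; it closes the cyclohexene ring and sets C12, C1′ and C2′.
2. Quinone 19 comes in one step from diosmetin by para-oxidation of the 3′-OH phenol; the chromone rings are bought.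
3. The Z-diene of 17 is unveiled last from a (Z)-alkenyl chloride; 7β-OH comes from allylic oxidation and Luche reduction of the 8(17)-ene.
4. Rings A and B are formed together by a Cp2TiCl (trivalent titanium) radical bicyclisation of a Sharpless epoxy alcohol, a chair–chair mimic of the cyclase step; C3 is then deoxygenated.
5. The acyclic chain is farnesyl acetate (ω-oxidised with SeO2) joined to a (Z)-2-chloropropenyl boronate. Ring order: A and B (step 5), then the cyclohexene ring (step 12).

## Route

**Step 1**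
Reactants: 1 (2E,6E)-farnesyl acetate
Product: 2 (2E,6E,10E)-12-hydroxy-3,7,11-trimethyldodeca-2,6,10-trien-1-yl acetate
Conditions: SeO2 (0.1 equiv), salicylic acid (0.1 equiv), t-BuOOH (3 equiv), CH2Cl2, 0 °C → rt
Reagents that add atoms: tert-butyl hydroperoxide `CC(C)(C)OO` (oxygen relayed through selenium dioxide `O=[Se]=O`)
Why: Catalytic SeO2 allylic oxidation (ene reaction, then [2,3]-sigmatropic shift) attacks the E-methyl of the terminal trisubstituted alkene, since the 2,3-alkene is deactivated by the allylic acetate; no stereocentre is formed and the new alkene is E.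

**Step 2**
Reactants: 3 propyne
Product: 5 2-[(Z)-2-chloroprop-1-en-1-yl]-4,4,5,5-tetramethyl-1,3,2-dioxaborolane, via dichloro(alkenyl)borane 4 (not isolated)
Conditions: BCl3 (1.0 equiv), CH2Cl2, −78 → 0 °C; then pinacol (1.1 equiv), 0 °C → rt
Reagents that add atoms: boron trichloride `ClB(Cl)Cl`; pinacol `CC(C)(O)C(C)(C)O`
Why: syn-1,2-Chloroboration (haloboration) of the terminal alkyne puts boron on the terminal carbon and chlorine on the internal carbon on the same side, which fixes the Z geometry that later becomes the 12Z diene; pinacol esterification gives a stable boronate.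

**Step 3**
Reactants: 2 (2E,6E,10E)-12-hydroxyfarnesyl acetate; 5 (Z)-2-chloropropenyl pinacol boronate
Product: 6 (2E,6E,10E,13Z)-14-chloro-2,6,10-trimethylpentadeca-2,6,10,13-tetraen-1-ol
Conditions: Pd(PPh3)4 (5 mol %), K2CO3 (2 equiv), THF/H2O (10:1), 50 °C
Reagents that add atoms: none
Why: Suzuki–Miyaura allyl–alkenyl coupling through a π-allyl palladium complex joins C11 to C12 at the unhindered allyl terminus with retention of all alkene geometries; zerovalent palladium with PPh3 ionises the allylic acetate but not the alkenyl C–Cl bond or the allylic alcohol.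

**Step 4**
Reactants: 6 chloro-tetraenol
Product: 7 [(2S,3S)-3-[(3E,7E,10Z)-11-chloro-3,7-dimethyldodeca-3,7,10-trien-1-yl]-2-methyloxiran-2-yl]methanol
Conditions: Ti(OiPr)4 (10 mol %), L-(+)-diethyl tartrate (12 mol %), t-BuOOH (2 equiv), 4 Å MS, CH2Cl2, −20 °C
Reagents that add atoms: tert-butyl hydroperoxide `CC(C)(C)OO`
Why: Katsuki–Sharpless asymmetric epoxidation of the (E)-2-methylallylic alcohol with the L-(+)-tartrate catalyst delivers oxygen to one face, setting the (2S,3S)-epoxide (future C4 and C3) in high ee; the other alkenes lack a directing hydroxyl and do not react.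

**Step 5**
Reactants: 7 (2S,3S)-epoxy alcohol
Product: 10 13-chloro-14,15-dinorlabda-8(17),12Z-diene-3β,18-diol, via trimethylsilyl ether 8 (not isolated), via bis(trimethylsilyl) ether 9 (not isolated)
Conditions: Cp2TiCl2 (20 mol %), Mn powder (8 equiv), Me3SiCl (4 equiv), 2,4,6-collidine (7 equiv), THF, rt; then 1 M HCl, THF
Reagents that add atoms: none
Why: Titanocene-mediated radical epoxy-polyene bicyclisation (Nugent–RajanBabu epoxide opening by trivalent titanium, then two 6-endo closures through a chair–chair array) gives the trans-decalin: the equatorial C3–O–Ti group relays the epoxide chirality to C5, C10 and C9, the silylated CH2O group on the planar C4 radical takes the equatorial 4α (C18) site as known for ω-oxygenated epoxyfarnesyl substrates, and the final tertiary radical is trapped by Cp2TiCl and loses a C17 hydrogen to give the 8(17)-alkene.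

**Step 6**
Reactants: 10 3β,18-diol
Product: 11 cyclic 3β,18-thionocarbonate of 10
Conditions: 1,1′-thiocarbonyldiimidazole (1.5 equiv), DMAP (cat.), toluene, 80 °C
Reagents that add atoms: 1,1′-thiocarbonyldiimidazole `S=C(n1ccnc1)n1ccnc1`
Why: Thiocarbonyl transfer closes the gauche 3β-OH/4α-CH2OH pair to a six-membered cyclic thionocarbonate, activating it for radical deoxygenation without touching a stereocentre.

**Step 7**
Reactants: 11 cyclic thionocarbonate
Product: 13 13-chloro-14,15-dinorlabda-8(17),12Z-dien-18-ol, via stannyl thiocarbonate 12 (not isolated)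
Conditions: Bu3SnH (1.5 equiv), AIBN (0.2 equiv), toluene, 90 °C; then NaOH (cat.), MeOH/H2O, rt
Reagents that add atoms: none
Why: Barton–McCombie deoxygenation: Bu3Sn• adds to C=S and the ring opens by β-scission toward the more stable secondary C3 radical, which takes hydrogen from Bu3SnH, so C3 loses its oxygen; hydrolysis of the remaining S-stannyl thiocarbonate frees the C18 alcohol, and the alkenyl chloride is inert to stannyl radicals.

**Step 8**
Reactants: 13 18-alcohol
Product: 15 13-chloro-18-hydroxy-14,15-dinorlabda-8(17),12Z-dien-7-one, via 7α-allylic alcohol 14 (not isolated)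
Conditions: SeO2 (0.5 equiv), t-BuOOH (2 equiv), CH2Cl2, 0 °C → rt; then MnO2 (15 equiv), CH2Cl2, rt
Reagents that add atoms: tert-butyl hydroperoxide `CC(C)(C)OO` (oxygen relayed through selenium dioxide `O=[Se]=O`)
Why: SeO2 allylic hydroxylation of the exocyclic alkene occurs at the ring CH2 (C7) to give the axial 7α-alcohol, the electron-poor chloroalkene not competing; MnO2 then oxidises only this allylic alcohol to the exocyclic enone, erasing the wrong C7 configuration.

**Step 9**
Reactants: 15 exocyclic enone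
Product: 16 13-chloro-14,15-dinorlabda-8(17),12Z-diene-7β,18-diol
Conditions: NaBH4 (1.1 equiv), CeCl3·7H2O (1.1 equiv), MeOH, −40 °C
Reagents that add atoms: none
Why: Luche 1,2-reduction: hydride attacks the C7 carbonyl axially from the α-face, giving the equatorial 7β-alcohol without conjugate reduction.

**Step 10**
Reactants: 16 7β,18-diol alkenyl chloride
Product: 17 (12Z)-labda-8(17),12,14-triene-7β,18-diol
Conditions: vinylboronic acid pinacol ester (2 equiv), Pd2(dba)3 (2.5 mol %), [HP(t-Bu)3]BF4 (10 mol %), K3PO4 (3 equiv), THF/H2O, 45 °C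
Reagents that add atoms: vinylboronic acid pinacol ester `C=CB1OC(C)(C)C(C)(C)O1`
Why: Suzuki–Miyaura coupling of the alkenyl chloride (oxidative addition enabled by the electron-rich P(t-Bu)3 ligand) proceeds with retention of alkene geometry, so the C11/Cl cis relationship becomes the 12Z diene.

**Step 11**
Reactants: 18 diosmetin (5,7,3′-trihydroxy-4′-methoxyflavone)
Product: 19 2-(5,7-dihydroxy-4-oxo-4H-chromen-2-yl)-5-methoxycyclohexa-2,5-diene-1,4-dione
Conditions: (KSO3)2NO (2.5 equiv), KH2PO4 buffer (pH 6), acetone/H2O, 0 °C → rt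
Reagents that add atoms: dipotassium nitrosodisulfonate `[K+].[K+].[O]N(S(=O)(=O)[O-])S(=O)(=O)[O-]`
Why: Teuber oxidation: the nitrosodisulfonate radical abstracts the hydrogen of the guaiacol-type 3′-OH (the chelated 5-OH and the vinylogous-acid 7-OH are much harder to oxidise) and a second equivalent couples at the free para position C6′, giving the 3′,6′-para-quinone; no stereocentre.

**Step 12**
Reactants: 17 (12Z)-triene diol; 19 flavone ring-B quinone
Product: 20 dichrostachine A
Conditions: CH2Cl2/THF (9:1), 1.0 GPa, 30 °C, 72 h, dark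
Reagents that add atoms: none
Why: Intermolecular endo Diels–Alder reaction: the methoxy-bearing alkene of 19 is deactivated as a vinylogous ester, so the diene adds across C1′=C2′ with C15 bonding to unsubstituted C2′ and C12 to C1′; with the quinone ring endo, the inside C11 substituent of the 12Z diene ends up cis to the flavonyl group and to H-2′ (a 12E diene would give the C12 epimer), and attack on the diene face syn to H-9, the other face being blocked by C8/C17 in the preferred side-chain rotamer, gives 12R and so the absolute configuration of all three new centres; the pressure offsets the low s-cis population of the Z diene without heat or acid.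

## Compound list

1 | (2E,6E)-farnesyl acetate | `CC(C)=CCC/C(C)=C/CC/C(C)=C/COC(C)=O` | starting material
2 | (2E,6E,10E)-12-hydroxy-3,7,11-trimethyldodeca-2,6,10-trien-1-yl acetate | `OC/C(C)=C/CC/C(C)=C/CC/C(C)=C/COC(C)=O` | intermediate
3 | propyne | `CC#C` | starting material
4 | dichloro[(Z)-2-chloroprop-1-en-1-yl]borane | `C/C(Cl)=C/B(Cl)Cl` | intermediate (not isolated)
5 | 2-[(Z)-2-chloroprop-1-en-1-yl]-4,4,5,5-tetramethyl-1,3,2-dioxaborolane | `C/C(Cl)=C/B1OC(C)(C)C(C)(C)O1` | intermediate
6 | (2E,6E,10E,13Z)-14-chloro-2,6,10-trimethylpentadeca-2,6,10,13-tetraen-1-ol | `OC/C(C)=C/CC/C(C)=C/CC/C(C)=C/C/C=C(\Cl)C` | intermediate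
7 | [(2S,3S)-3-[(3E,7E,10Z)-11-chloro-3,7-dimethyldodeca-3,7,10-trien-1-yl]-2-methyloxiran-2-yl]methanol | `OC[C@]1(C)O[C@H]1CC/C(C)=C/CC/C(C)=C/C/C=C(\Cl)C` | intermediate
8 | trimethylsilyl ether of 7 | `C[Si](C)(C)OC[C@]1(C)O[C@H]1CC/C(C)=C/CC/C(C)=C/C/C=C(\Cl)C` | intermediate (not isolated)
9 | 3β,18-bis(trimethylsilyl) ether of 10 | `C=C1CC[C@H]2[C@](C)(CO[Si](C)(C)C)[C@@H](O[Si](C)(C)C)CC[C@]2(C)[C@H]1C/C=C(\Cl)C` | intermediate (not isolated)
10 | 13-chloro-14,15-dinorlabda-8(17),12Z-diene-3β,18-diol | `C=C1CC[C@H]2[C@](C)(CO)[C@@H](O)CC[C@]2(C)[C@H]1C/C=C(\Cl)C` | intermediate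
11 | cyclic 3β,18-thionocarbonate of 10 | `C=C1CC[C@H]2[C@]3(C)COC(=S)O[C@H]3CC[C@]2(C)[C@H]1C/C=C(\Cl)C` | intermediate
12 | 18-O-[(tributylstannylsulfanyl)carbonyl] derivative of 13 | `C=C1CC[C@H]2[C@](C)(COC(=O)S[Sn](CCCC)(CCCC)CCCC)CCC[C@]2(C)[C@H]1C/C=C(\Cl)C` | intermediate (not isolated)
13 | 13-chloro-14,15-dinorlabda-8(17),12Z-dien-18-ol | `C=C1CC[C@H]2[C@](C)(CO)CCC[C@]2(C)[C@H]1C/C=C(\Cl)C` | intermediate
14 | 13-chloro-14,15-dinorlabda-8(17),12Z-diene-7α,18-diol | `C=C1[C@H](O)C[C@H]2[C@](C)(CO)CCC[C@]2(C)[C@H]1C/C=C(\Cl)C` | intermediate (not isolated)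
15 | 13-chloro-18-hydroxy-14,15-dinorlabda-8(17),12Z-dien-7-one | `C=C1C(=O)C[C@H]2[C@](C)(CO)CCC[C@]2(C)[C@H]1C/C=C(\Cl)C` | intermediate
16 | 13-chloro-14,15-dinorlabda-8(17),12Z-diene-7β,18-diol | `C=C1[C@@H](O)C[C@H]2[C@](C)(CO)CCC[C@]2(C)[C@H]1C/C=C(\Cl)C` | intermediate
17 | (12Z)-labda-8(17),12,14-triene-7β,18-diol | `C=C1[C@@H](O)C[C@H]2[C@](C)(CO)CCC[C@]2(C)[C@H]1C/C=C(\C=C)C` | intermediate
18 | diosmetin | `COc1ccc(cc1O)-c1cc(=O)c2c(O)cc(O)cc2o1` | starting material
19 | 2-(5,7-dihydroxy-4-oxo-4H-chromen-2-yl)-5-methoxycyclohexa-2,5-diene-1,4-dione | `COC1=CC(=O)C(=CC1=O)c1cc(=O)c2c(O)cc(O)cc2o1` | intermediate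
20 | dichrostachine A | `C=C1[C@@H](O)C[C@H]2[C@](C)(CO)CCC[C@]2(C)[C@H]1C[C@@H]1C(C)=CC[C@H]2C(=O)C(OC)=CC(=O)[C@@]12c1cc(=O)c2c(O)cc(O)cc2o1` | target

## Count and risks

Total steps: 12. Longest linear sequence: 10 (steps 1, 3, 4, 5, 6, 7, 8, 9, 10, 12, from compound 1).

The three steps most likely to fail are steps 12, 5 and 11.

**Step 12 (Z-diene Diels–Alder; rate, regiochemistry and facial selectivity are all unproven for this pair).** The fallback sets out from 17 and comes back at 20. Both hydroxyls of 17 are silylated (TBSOTf, 2,6-lutidine, CH2Cl2) to give (12Z)-7β,18-bis(tert-butyldimethylsilyloxy)labda-8(17),12,14-triene F1. F1 is combined with 19 under Lewis-acid catalysis (Sc(OTf)3, 10–20 mol %, CH2Cl2/MeCN, −30 °C) instead of pressure. The Lewis acid lowers the quinone LUMO and makes the transition state more asynchronous, which tolerates the inside C11 substituent and reinforces C15-to-C2′ bonding. This gives the 7,18-bis(tert-butyldimethylsilyl) ether of dichrostachine A F2, and HF·pyridine in THF then frees both alcohols to give 20.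

**Step 5 (radical bicyclisation; moderate yield, and the C4 configuration rests on an equatorial preference rather than on a stereospecific event).** The fallback sets out from 7 and comes back at 10. Compound 7 is protected (TBDPSCl, imidazole) as the tert-butyldiphenylsilyl ether of 7 F3. A cationic epoxide-initiated bicyclisation (MeAlCl2, CH2Cl2, −78 °C) then opens the epoxide anti and in concert with attack of the 5(10)-alkene, so C4 is set stereospecifically from the E-derived epoxide. The price is an 8(17)-ene/7-ene mixture, which is separated on AgNO3-impregnated silica. The product, 13-chloro-18-(tert-butyldiphenylsilyloxy)-14,15-dinorlabda-8(17),12Z-dien-3β-ol F4, is desilylated with Bu4NF to give 10.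

**Step 11 (Teuber oxidation on an unprotected polyphenol of low solubility; ring A may be attacked).** The fallback sets out from 18 and comes back at 19. The acidic 7-OH is masked first (TBSCl 1.0 equiv, Et3N, DMF) to give 7-O-(tert-butyldimethylsilyl)diosmetin F5, which leaves only the chelated 5-OH on ring A and makes the substrate soluble. Oxidation with (KSO3)2NO as in step 11 gives the 7-O-(tert-butyldimethylsilyl) ether of quinone 19 F6, and KHF2 in MeOH removes the phenolic silyl group to give 19.

## Further compounds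

F1 | step 12 | (12Z)-7β,18-bis(tert-butyldimethylsilyloxy)labda-8(17),12,14-triene | `C=C1[C@@H](O[Si](C)(C)C(C)(C)C)C[C@H]2[C@](C)(CO[Si](C)(C)C(C)(C)C)CCC[C@]2(C)[C@H]1C/C=C(\C=C)C`
F2 | step 12 | 7,18-bis(tert-butyldimethylsilyl) ether of dichrostachine A | `C=C1[C@@H](O[Si](C)(C)C(C)(C)C)C[C@H]2[C@](C)(CO[Si](C)(C)C(C)(C)C)CCC[C@]2(C)[C@H]1C[C@@H]1C(C)=CC[C@H]2C(=O)C(OC)=CC(=O)[C@@]12c1cc(=O)c2c(O)cc(O)cc2o1`
F3 | step 5 | tert-butyldiphenylsilyl ether of 7 | `CC(C)(C)[Si](OC[C@]1(C)O[C@H]1CC/C(C)=C/CC/C(C)=C/C/C=C(\Cl)C)(c1ccccc1)c1ccccc1`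
F4 | step 5 | 13-chloro-18-(tert-butyldiphenylsilyloxy)-14,15-dinorlabda-8(17),12Z-dien-3β-ol | `C=C1CC[C@H]2[C@](C)(CO[Si](c3ccccc3)(c3ccccc3)C(C)(C)C)[C@@H](O)CC[C@]2(C)[C@H]1C/C=C(\Cl)C`
F5 | step 11 | 7-O-(tert-butyldimethylsilyl)diosmetin | `COc1ccc(cc1O)-c1cc(=O)c2c(O)cc(O[Si](C)(C)C(C)(C)C)cc2o1`
F6 | step 11 | 7-O-(tert-butyldimethylsilyl) ether of quinone 19 | `COC1=CC(=O)C(=CC1=O)c1cc(=O)c2c(O)cc(O[Si](C)(C)C(C)(C)C)cc2o1`
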